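**Retrosynthetic overview**
- Late stage: the ring oxirane comes from peracid attack on the outer face of the E C1=C10 alkene. The C3 isovalerate comes from acylation, and the C3 carbinol from peripheral hydride attack on the ring ketone.
- Ten-membered ring: the C3–C4 bond is closed by an intramolecular Nozaki–Hiyama–Kishi coupling of a Z alkenyl iodide and a β,γ-unsaturated aldehyde.
- C7–C8 bond and trans α-methylene lactone: a Zn Barbier coupling joins a 3-(bromomethyl)butenolide to the C8 aldehyde and gives the 8α-OH. Mitsunobu esterification using the epoxy acid then inverts C8 to 8β.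
- Three fragments: the butenolide (acrolein plus propynyl Grignard, Sharpless kinetic resolution sets C6, ring-closing metathesis), the C8–C3 aldehyde (pent-3-yn-1-ol plus oxirane), and the epoxy acid (tiglyl alcohol, Sharpless epoxidation).
- Ring order: side-chain oxirane and butenolide (separately), then the ten-membered carbocycle, then the C1–C10 oxirane.

Assumption: the SMILES is taken literally. Its C8 acyl group is the (2S,3R)-2,3-dimethyloxirane-2-carboxylate, whose two methyl groups are cis, so it is the epoxide of tiglic acid and not of angelic acid. Germacrane numbering (C1–C15) is used for positions in all intermediates.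

**Fragment 1: bromobutenolide**

Step 1
Reactants: 1 acrolein (prop-2-enal); 2 prop-1-yn-1-ylmagnesium bromide
Product: 3 (±)-hex-1-en-4-yn-3-ol
Conditions: THF, −78 → 0 °C; aqueous work-up
Reagents that add atoms: none
Why: Grignard 1,2-addition of the alkynyl nucleophile to the enal carbonyl is fast and clean at low temperature; the new carbinol centre (future C6) is racemic here and is resolved in step 3.

Step 2
Reactants: 3 (±)-hex-1-en-4-yn-3-ol
Product: 5 (±)-(4Z)-5-iodohexa-1,4-dien-3-ol, via cyclic vinylalanate 4 (not isolated)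
Conditions: NaAlH2(OCH2CH2OMe)2 (1.5 equiv), THF, 0 °C → rt; then I2, −78 °C; aqueous work-up
Reagents that add atoms: iodine, I-I
Why: Hydroxyl-directed trans-hydroalumination of the propargylic alcohol puts aluminium on the distal alkyne carbon inside a five-membered ring, and iodinolysis with retention gives only the Z iodoalkene (iodine cis to the carbinol carbon), which fixes the Z C4=C5 geometry; the isolated vinyl group is inert.

Step 3
Reactants: 5 (±)-(4Z)-5-iodohexa-1,4-dien-3-ol
Product: 6 (3S,4Z)-5-iodohexa-1,4-dien-3-ol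
Conditions: Ti(OiPr)4 (0.15 equiv), L-(+)-diisopropyl tartrate (0.2 equiv), t-BuOOH (0.6 equiv), 4 Å molecular sieves, CH2Cl2, −20 °C, stopped at ca. 55 % conversion
Reagents that add atoms: none
Why: Sharpless kinetic resolution: with the L-(+)-tartrate catalyst the R alcohol is epoxidised at its vinyl group far faster than the S alcohol, so the S enantiomer (C6 of the target) is recovered in high ee, while the electron-poor Z iodoalkene is not oxidised.

Step 4
Reactants: 6 (3S,4Z)-5-iodohexa-1,4-dien-3-ol; 7 2-(bromomethyl)prop-2-enoic acid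
Product: 8 (3S,4Z)-5-iodohexa-1,4-dien-3-yl 2-(bromomethyl)prop-2-enoate
Conditions: DCC (1.1 equiv), DMAP (0.05 equiv), CH2Cl2, 0 °C
Reagents that add atoms: none
Why: Steglich esterification acylates the alcohol at oxygen without touching C6, and at 0 °C the allylic bromide and the alkenyl iodide survive.

Step 5
Reactants: 8 (3S,4Z)-5-iodohexa-1,4-dien-3-yl 2-(bromomethyl)prop-2-enoate
Product: 9 (5S)-3-(bromomethyl)-5-[(1Z)-2-iodoprop-1-en-1-yl]furan-2(5H)-one
Conditions: (H2IMes)(PCy3)Cl2Ru=CHPh (second-generation Grubbs catalyst, 5 mol %), CH2Cl2 (5 mM), reflux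
Reagents that add atoms: none
Why: Ring-closing metathesis starts at the monosubstituted vinyl group and closes onto the acrylate alkene to give the five-membered butenolide with loss of ethene; the trisubstituted iodoalkene and the allylic bromide are spectators and C6 is untouched.

**Fragment 2: C8–C3 aldehyde**

Step 6
Reactants: 10 pent-3-yn-1-ol
Product: 11 tert-butyl(dimethyl)(pent-3-yn-1-yloxy)silane
Conditions: TBSCl, imidazole, CH2Cl2, rt
Reagents that add atoms: tert-butyldimethylsilyl chloride, CC(C)(C)[Si](C)(C)Cl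
Why: Standard silylation of the primary alcohol protects the future C3 oxygen through the organometallic steps.

Step 7
Reactants: 11 tert-butyl(dimethyl)(pent-3-yn-1-yloxy)silane
Product: 13 tert-butyl{[(3E)-4-iodopent-3-en-1-yl]oxy}dimethylsilane, via alkenylzirconocene chloride 12 (not isolated)
Conditions: Cp2Zr(H)Cl (2 equiv), THF, 40 °C; then I2, 0 °C
Reagents that add atoms: iodine, I-I
Why: Hydrozirconation is a syn addition and, with excess reagent under equilibrating conditions, zirconium ends on the less hindered methyl-bearing carbon; iodinolysis with retention gives the E iodide that fixes the E C1=C10 geometry.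

Step 8
Reactants: 13 tert-butyl{[(3E)-4-iodopent-3-en-1-yl]oxy}dimethylsilane; 14 oxirane
Product: 16 (3E)-6-{[tert-butyl(dimethyl)silyl]oxy}-3-methylhex-3-en-1-ol, via alkenyllithium 15 (not isolated)
Conditions: t-BuLi (2.1 equiv), Et2O, −78 °C; then 14, −78 → 0 °C; aqueous work-up
Reagents that add atoms: none
Why: Lithium–iodine exchange occurs with retention of alkene geometry and the alkenyllithium opens oxirane by SN2 attack, adding C9 and C8 as a free primary alcohol while the silyl ether stays on.

Step 9
Reactants: 16 (3E)-6-{[tert-butyl(dimethyl)silyl]oxy}-3-methylhex-3-en-1-ol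
Product: 17 (3E)-6-{[tert-butyl(dimethyl)silyl]oxy}-3-methylhex-3-enal
Conditions: Dess–Martin periodinane, CH2Cl2, 0 °C; used at once
Reagents that add atoms: none
Why: Dess–Martin oxidation is mild enough to stop at the β,γ-unsaturated aldehyde without moving the alkene into conjugation.

**Fragment 3: epoxy acid**

Step 10
Reactants: 18 (2E)-2-methylbut-2-en-1-ol (tiglyl alcohol)
Product: 19 [(2R,3R)-2,3-dimethyloxiran-2-yl]methanol
Conditions: Ti(OiPr)4 (5 mol %), D-(−)-diethyl tartrate (7 mol %), t-BuOOH, 4 Å molecular sieves, CH2Cl2, −20 °C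
Reagents that add atoms: tert-butyl hydroperoxide, CC(C)(C)OO
Why: Sharpless asymmetric epoxidation of the E allylic alcohol is stereospecific (the methyl groups stay cis) and the D-(−)-tartrate delivers oxygen to the face that gives the 2R,3R epoxy alcohol.

Step 11
Reactants: 19 [(2R,3R)-2,3-dimethyloxiran-2-yl]methanol
Product: 20 (2S,3R)-2,3-dimethyloxirane-2-carboxylic acid
Conditions: RuCl3·xH2O (2 mol %), NaIO4 (3 equiv), CCl4/MeCN/H2O, 0 °C → rt
Reagents that add atoms: sodium periodate (terminal oxygen source), [Na+].[O-]I(=O)(=O)=O; water (hydrates the aldehyde stage), O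
Why: Sharpless ruthenium tetroxide oxidation takes the primary alcohol to the acid without opening the trisubstituted oxirane; both centres are kept and C2 only changes its descriptor from R to S because of the priority change.

**Assembly**

Step 12
Reactants: 9 (5S)-3-(bromomethyl)-5-[(1Z)-2-iodoprop-1-en-1-yl]furan-2(5H)-one; 17 (3E)-6-{[tert-butyl(dimethyl)silyl]oxy}-3-methylhex-3-enal
Product: 22 (4R,5S)-4-[(1S,3E)-6-{[tert-butyl(dimethyl)silyl]oxy}-1-hydroxy-3-methylhex-3-en-1-yl]-5-[(1Z)-2-iodoprop-1-en-1-yl]-3-methylideneoxolan-2-one (6S,7R,8S; 8α-alcohol), via allylzinc bromide 21 (not isolated)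
Conditions: Zn dust, THF/saturated aqueous NH4Cl, 0 °C → rt
Reagents that add atoms: none
Why: Barbier allylation: the allylzinc reacts at its γ-carbon (C7) on the face anti to the C6 alkenyl group through a Zimmerman–Traxler chair in which the ring-locked E-type allyl unit gives the anti adduct, so the trans lactone (7R), the exocyclic methylene and the 8S (8α) alcohol are set together, and zinc in aqueous NH4Cl leaves the alkenyl iodide, the silyl ether and the skipped alkene alone.

Step 13
Reactants: 22 the 8α-alcohol; 20 (2S,3R)-2,3-dimethyloxirane-2-carboxylic acid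
Product: 23 (1R,3E)-6-{[tert-butyl(dimethyl)silyl]oxy}-1-{(2S,3R)-2-[(1Z)-2-iodoprop-1-en-1-yl]-4-methylidene-5-oxooxolan-3-yl}-3-methylhex-3-en-1-yl (2S,3R)-2,3-dimethyloxirane-2-carboxylate (6S,7R,8R; 8β-ester)
Conditions: PPh3 and DIAD premixed, toluene, 0 °C → rt
Reagents that add atoms: none
Why: Mitsunobu esterification displaces the activated C8 oxygen by the carboxylate of 20 in an SN2 step, so the acyl group is installed and C8 is inverted from S to the required R (8β) in the same operation; the oxirane centres of 20 are not involved.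

Step 14
Reactants: 23 the 8β-ester silyl ether
Product: 24 primary alcohol (23 with C3–OH in place of C3–OTBS; 6S,7R,8R)
Conditions: HF·pyridine, pyridine, THF, 0 °C → rt
Reagents that add atoms: none
Why: Fluoride-mediated desilylation under buffered, base-free conditions frees the primary alcohol and spares the α-methylene lactone, both ester groups and the glycidic oxirane.

Step 15
Reactants: 24 the primary alcohol
Product: 25 iodo aldehyde (C3 aldehyde, Z C4 iodide; 6S,7R,8R)
Conditions: Dess–Martin periodinane, CH2Cl2, 0 °C; used at once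
Reagents that add atoms: none
Why: Dess–Martin oxidation gives the sensitive β,γ-unsaturated aldehyde without base, so neither alkene migration nor addition to the methylene lactone occurs.

Step 16
Reactants: 25 the iodo aldehyde
Product: 27 3α-hydroxy-8β-[(2S,3R)-2,3-dimethyloxirane-2-carbonyloxy]germacra-1(10)E,4Z,11(13)-trien-12,6α-olide (3R,6R,7R,8R), via alkenylchromium dichloride 26 (not isolated)
Conditions: CrCl2 (10 equiv), NiCl2 (0.1 equiv), DMSO, 2 mM, slow addition, rt; aqueous work-up
Reagents that add atoms: none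
Why: Intramolecular Nozaki–Hiyama–Kishi reaction: zerovalent nickel inserts into the carbon–iodine bond with retention of the Z geometry, transmetalation gives a chemoselective alkenylchromium that adds only to the aldehyde, and high dilution favours the ten-membered ring; the bulky O–Cr group should sit on the ring periphery (3R alcohol), but the C3 configuration does not matter because step 17 removes it.

Step 17
Reactants: 27 the macrocyclic allylic alcohol (any 3S epimer is carried along)
Product: 28 3-oxo-8β-[(2S,3R)-2,3-dimethyloxirane-2-carbonyloxy]germacra-1(10)E,4Z,11(13)-trien-12,6α-olide (6R,7R,8R)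
Conditions: Dess–Martin periodinane, CH2Cl2, 0 °C → rt
Reagents that add atoms: none
Why: Dess–Martin oxidation converts either C3 epimer into the same ketone without base, so the doubly activated C2 methylene is not enolised.

Step 18
Reactants: 28 the ring ketone
Product: 29 3β-hydroxy-8β-[(2S,3R)-2,3-dimethyloxirane-2-carbonyloxy]germacra-1(10)E,4Z,11(13)-trien-12,6α-olide (3S,6R,7R,8R)
Conditions: NaBH4, CeCl3·7H2O, MeOH, −78 °C
Reagents that add atoms: none
Why: Luche reduction gives 1,2-reduction faster than conjugate reduction of the methylene lactone, and because the inner face of the twisted C3 carbonyl is blocked by H6 and the ring, hydride attacks from the periphery (macrocyclic stereocontrol) and pushes the oxygen inward to give the 3S (3β) alcohol.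

Step 19
Reactants: 29 the 3β-alcohol; 30 3-methylbutanoic anhydride (isovaleric anhydride)
Product: 31 3β-(3-methylbutanoyloxy)-8β-[(2S,3R)-2,3-dimethyloxirane-2-carbonyloxy]germacra-1(10)E,4Z,11(13)-trien-12,6α-olide (3S,6R,7R,8R)
Conditions: DMAP (0.2 equiv), pyridine, CH2Cl2, 0 °C → rt
Reagents that add atoms: none
Why: DMAP-catalysed acylation esterifies the only free hydroxyl with retention at C3.

Step 20
Reactants: 31 the diester triene
Product: 32 target CNP0167461.3 (1R,3S,6R,7R,8R,10R; side chain 2S,3R)
Conditions: mCPBA (1.05 equiv), CH2Cl2, −20 → 0 °C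
Reagents that add atoms: 3-chloroperoxybenzoic acid, O=C(OO)c1cccc(Cl)c1
Why: Prilezhaev epoxidation is chemoselective for the strained, electron-rich E C1=C10 alkene (C4=C5 is deactivated by two allylic acyloxy groups and the methylene lactone is electron-poor), it is stereospecific for the trans oxirane, and attack on the only exposed outer face of the conformer with the C10 methyl on the β face gives the 1R,10R (1β,10α) epoxide.

**Compound list**
1 | acrolein (prop-2-enal) | C=CC=O | starting material
2 | prop-1-yn-1-ylmagnesium bromide | CC#C[Mg]Br | starting material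
3 | (±)-hex-1-en-4-yn-3-ol | C=CC(O)C#CC | intermediate
4 | cyclic vinylalanate (sodium 2,2-bis(2-methoxyethoxy)-3-methyl-5-vinyl-2,5-dihydro-1,2-oxaaluminol-2-uide) | [Na+].C=CC1C=C(C)[Al-](OCCOC)(OCCOC)O1 | intermediate
5 | (±)-(4Z)-5-iodohexa-1,4-dien-3-ol | C=CC(O)/C=C(/C)I | intermediate
6 | (3S,4Z)-5-iodohexa-1,4-dien-3-ol | C=C[C@H](O)/C=C(/C)I | intermediate
7 | 2-(bromomethyl)prop-2-enoic acid | C=C(CBr)C(=O)O | starting material
8 | (3S,4Z)-5-iodohexa-1,4-dien-3-yl 2-(bromomethyl)prop-2-enoate | C=C[C@H](OC(=O)C(=C)CBr)/C=C(/C)I | intermediate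
9 | (5S)-3-(bromomethyl)-5-[(1Z)-2-iodoprop-1-en-1-yl]furan-2(5H)-one | O=C1O[C@H](/C=C(/C)I)C=C1CBr | intermediate
10 | pent-3-yn-1-ol | CC#CCCO | starting material
11 | tert-butyl(dimethyl)(pent-3-yn-1-yloxy)silane | CC#CCCO[Si](C)(C)C(C)(C)C | intermediate
12 | alkenylzirconocene chloride (Zr on the methyl-bearing carbon, Zr trans to the CH2CH2OTBS chain) | C/C(=C\CCO[Si](C)(C)C(C)(C)C)[Zr](Cl)(C1C=CC=C1)C1C=CC=C1 | intermediate
13 | tert-butyl{[(3E)-4-iodopent-3-en-1-yl]oxy}dimethylsilane | C/C(I)=C\CCO[Si](C)(C)C(C)(C)C | intermediate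
14 | oxirane | C1CO1 | starting material
15 | alkenyllithium from 13 (geometry retained) | C/C([Li])=C\CCO[Si](C)(C)C(C)(C)C | intermediate
16 | (3E)-6-{[tert-butyl(dimethyl)silyl]oxy}-3-methylhex-3-en-1-ol | OCC/C(C)=C/CCO[Si](C)(C)C(C)(C)C | intermediate
17 | (3E)-6-{[tert-butyl(dimethyl)silyl]oxy}-3-methylhex-3-enal | O=CC/C(C)=C/CCO[Si](C)(C)C(C)(C)C | intermediate
18 | (2E)-2-methylbut-2-en-1-ol | C/C=C(\C)CO | starting material
19 | [(2R,3R)-2,3-dimethyloxiran-2-yl]methanol | OC[C@@]1(C)O[C@@H]1C | intermediate
20 | (2S,3R)-2,3-dimethyloxirane-2-carboxylic acid | OC(=O)[C@@]1(C)O[C@@H]1C | intermediate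
21 | allylzinc bromide from 9 | O=C1O[C@H](/C=C(/C)I)C=C1C[Zn]Br | intermediate
22 | Barbier adduct, 8α-alcohol (6S,7R,8S) | C=C1C(=O)O[C@H](/C=C(/C)I)[C@H]1[C@@H](O)C/C(C)=C/CCO[Si](C)(C)C(C)(C)C | intermediate
23 | 8β-epoxy ester, silyl ether (6S,7R,8R) | C=C1C(=O)O[C@H](/C=C(/C)I)[C@H]1[C@H](OC(=O)[C@@]2(C)O[C@@H]2C)C/C(C)=C/CCO[Si](C)(C)C(C)(C)C | intermediate
24 | 8β-epoxy ester, C3 primary alcohol | C=C1C(=O)O[C@H](/C=C(/C)I)[C@H]1[C@H](OC(=O)[C@@]2(C)O[C@@H]2C)C/C(C)=C/CCO | intermediate
25 | 8β-epoxy ester, C3 aldehyde (iodo aldehyde) | C=C1C(=O)O[C@H](/C=C(/C)I)[C@H]1[C@H](OC(=O)[C@@]2(C)O[C@@H]2C)C/C(C)=C/CC=O | intermediate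
26 | alkenylchromium dichloride from 25 | C=C1C(=O)O[C@H](/C=C(/C)[Cr](Cl)Cl)[C@H]1[C@H](OC(=O)[C@@]2(C)O[C@@H]2C)C/C(C)=C/CC=O | intermediate
27 | macrocyclic 3α-alcohol (3R,6R,7R,8R) | C=C1C(=O)O[C@@H]2/C=C(/C)[C@H](O)C/C=C(\C)C[C@@H](OC(=O)[C@@]3(C)O[C@@H]3C)[C@@H]12 | intermediate
28 | macrocyclic 3-ketone (6R,7R,8R) | C=C1C(=O)O[C@@H]2/C=C(/C)C(=O)C/C=C(\C)C[C@@H](OC(=O)[C@@]3(C)O[C@@H]3C)[C@@H]12 | intermediate
29 | macrocyclic 3β-alcohol (3S,6R,7R,8R) | C=C1C(=O)O[C@@H]2/C=C(/C)[C@@H](O)C/C=C(\C)C[C@@H](OC(=O)[C@@]3(C)O[C@@H]3C)[C@@H]12 | intermediate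
30 | 3-methylbutanoic anhydride | CC(C)CC(=O)OC(=O)CC(C)C | starting material
31 | 3β-isovalerate triene (3S,6R,7R,8R) | C=C1C(=O)O[C@@H]2/C=C(/C)[C@@H](OC(=O)CC(C)C)C/C=C(\C)C[C@@H](OC(=O)[C@@]3(C)O[C@@H]3C)[C@@H]12 | intermediate
32 | CNP0167461.3 (1R,3S,6R,7R,8R,10R; acyl 2S,3R) | C=C1C(=O)O[C@@H]2/C=C(/C)[C@@H](OC(=O)CC(C)C)C[C@H]3O[C@]3(C)C[C@@H](OC(=O)[C@@]3(C)O[C@@H]3C)[C@@H]12 | target

**Total step count:** 20. **Longest linear sequence:** 14 (steps 1–5, then 12–20).

**Three steps most likely to fail**

Step 13 (Mitsunobu inversion at C8). The carbinol is hindered and both neighbouring C–H bonds (C7, C9) are allylic, so elimination to dienes can win. PPh3 can also add to the methylene lactone. The fallback builds the 7,8-syn relationship directly and needs no inversion. It sets out from 6 and comes back at 23. Commercial ethyl 2-[(trimethylsilyl)methyl]prop-2-enoate is hydrolysed with LiOH to 2-[(trimethylsilyl)methyl]prop-2-enoic acid F1. Steglich esterification of 6 gives (3S,4Z)-5-iodohexa-1,4-dien-3-yl 2-[(trimethylsilyl)methyl]prop-2-enoate F2. Ring-closing metathesis as in step 5 gives the allylsilane butenolide (5S)-5-[(1Z)-2-iodoprop-1-en-1-yl]-3-[(trimethylsilyl)methyl]furan-2(5H)-one F3. A BF3·OEt2-promoted Hosomi–Sakurai addition of F3 to aldehyde 17 at −78 °C runs through an open antiperiplanar transition state. For an E-type allylsilane this is syn-selective, and attack is still anti to the C6 substituent, so it should give the 8β-alcohol (C8 epimer of 22) F4. Plain Steglich esterification of F4 with 20, with retention at C8, gives 23.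

Step 16 (Ni/Cr ring closure). The risks are ring strain and oligomerisation, drift of the skipped enal into conjugation on trivalent chromium, and attack of divalent chromium on the glycidic ester. The fallback is an acylative Stille macrocyclisation. It avoids chromium and the aldehyde, and gives the ketone directly. It sets out from 25 and comes back at 28. Pinnick oxidation (NaClO2, NaH2PO4, 2-methylbut-2-ene) gives the iodo carboxylic acid F5. Hexamethylditin with Pd(PPh3)4 exchanges iodine for tin with retention to give the trimethylstannyl carboxylic acid F6. 1-Chloro-N,N,2-trimethylprop-1-en-1-amine converts F6 under neutral conditions into the trimethylstannyl acid chloride F7. F7 is added slowly to Pd2(dba)3/AsPh3 in toluene at high dilution and closes the C3–C4 bond to give 28, so steps 16 and 17 are both skipped.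

Step 18 (Luche reduction). The risks are the wrong C3 epimer if the ring conformer differs from the model, and some hydride addition to the methylene lactone. The fallback moves the epoxidation forward and uses chelation in place of ring shape. It sets out from 28 and comes back at 32. mCPBA epoxidises the C1=C10 alkene of 28 to give the 1β,10α-epoxy 3-ketone F8. Zn(BH4)2 in Et2O at −20 °C chelates the ketone oxygen and the oxirane oxygen on C1. It delivers hydride to give the 1,3-syn product, the 1β,10α-epoxy 3β-alcohol (3-O-deacyl target) F9. Acylation of F9 with 30 under the conditions of step 19 gives 32.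

**Further compounds**
F1 | step 13 | 2-[(trimethylsilyl)methyl]prop-2-enoic acid | C=C(C[Si](C)(C)C)C(=O)O
F2 | step 13 | (3S,4Z)-5-iodohexa-1,4-dien-3-yl 2-[(trimethylsilyl)methyl]prop-2-enoate | C=C[C@H](OC(=O)C(=C)C[Si](C)(C)C)/C=C(/C)I
F3 | step 13 | (5S)-5-[(1Z)-2-iodoprop-1-en-1-yl]-3-[(trimethylsilyl)methyl]furan-2(5H)-one | O=C1O[C@H](/C=C(/C)I)C=C1C[Si](C)(C)C
F4 | step 13 | 8β-alcohol (C8 epimer of 22; 6S,7R,8R) | C=C1C(=O)O[C@H](/C=C(/C)I)[C@H]1[C@H](O)C/C(C)=C/CCO[Si](C)(C)C(C)(C)C
F5 | step 16 | iodo carboxylic acid (C3 acid from 25) | C=C1C(=O)O[C@H](/C=C(/C)I)[C@H]1[C@H](OC(=O)[C@@]2(C)O[C@@H]2C)C/C(C)=C/CC(=O)O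
F6 | step 16 | trimethylstannyl carboxylic acid | C=C1C(=O)O[C@H](/C=C(/C)[Sn](C)(C)C)[C@H]1[C@H](OC(=O)[C@@]2(C)O[C@@H]2C)C/C(C)=C/CC(=O)O
F7 | step 16 | trimethylstannyl acid chloride | C=C1C(=O)O[C@H](/C=C(/C)[Sn](C)(C)C)[C@H]1[C@H](OC(=O)[C@@]2(C)O[C@@H]2C)C/C(C)=C/CC(=O)Cl
F8 | step 18 | 1β,10α-epoxy 3-ketone (1R,6R,7R,8R,10R) | C=C1C(=O)O[C@@H]2/C=C(/C)C(=O)C[C@H]3O[C@]3(C)C[C@@H](OC(=O)[C@@]3(C)O[C@@H]3C)[C@@H]12
F9 | step 18 | 1β,10α-epoxy 3β-alcohol (3-O-deacyl target; 1R,3S,6R,7R,8R,10R) | C=C1C(=O)O[C@@H]2/C=C(/C)[C@@H](O)C[C@H]3O[C@]3(C)C[C@@H](OC(=O)[C@@]3(C)O[C@@H]3C)[C@@H]12
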